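At early times the gamma run was still moving: the complex with one exchanged read 14.1% at 1.00 h and 9.8% at 2.50 h. It then sat round 9.90% with no trend. What did that plateau say about two new flasks, Monday's and Friday's?

common to all: starting complex 19 mM

| charge | incoming ligand | leaving ligand | remark | time |
|---|---|---|---|---|
| theta | 23 mM | 38 mM | run made earlier |  |
| epsilon | 36 mM | 38 mM | run made earlier |  |
| gamma | 61 mM | 38 mM | run made earlier |  |
| Monday's | 22.8 mM | 38.0 mM |  | 25 h |
| Friday's | 57.0 mM | 38.0 mM |  | 25 h |

| run | time / h | complex with one exchanged / % |
|---|---|---|
| theta | 1.00 | 21.5 |
| theta | 2.50 | 21.4 |
| theta | 5.00 | 21.3 |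
| theta | 12.0 | 21.4 |
| epsilon | 3.00 | 19.6 |
| epsilon | 6.00 | 18.6 |
| epsilon | 10.0 | 18.6 |
| epsilon | 12.0 | 19.1 |
| gamma | 1.00 | 14.1 |
| gamma | 2.50 | 9.8 |
| gamma | 5.00 | 10.5 |
| gamma | 12.0 | 9.4 |

(readings scatter by 0.3 percentage points)



1. which of these holds the largest part of the starting complex at the end of Monday's (starting complex / complex with two exchanged / complex with one exchanged / complex with three exchanged)
2. which of these holds the largest part of the starting complex at the end of Friday's (starting complex / complex with two exchanged / complex with one exchanged / complex with three exchanged)
3. final complex with one exchanged in Friday's, as a percentage of the starting complex charged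

Was the asked time on the plateau? Friday's ended at 25 h, twice the time of the last gamma reading, so I took its end to be the plateau.

Which plateau? The earlier runs differed in one charge, so I ordered them by equivalents, the incoming ligand charged per starting complex; Friday's had 3.00. Theta stood at 1.21 with readings averaging 21.4%. Epsilon stood at 1.89 with 18.8% over its last readings, and gamma at 3.21. From epsilon to gamma the plateau dropped 6.7 percentage points per equivalent. Friday's lay 0.210 equivalents below gamma, so I expected 11.3%. The readings show one form, so I did not split the rest myself.

The forecast named starting complex for Monday's, complex with two exchanged for Friday's and 11% for the amount asked, calling the complex with one exchanged “a poorly populated intermediate”.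

Monday's ended with starting complex largest at 55.3%. Friday's ended with complex with two exchanged largest at 70.6% and 10.9% of complex with one exchanged, against my 11.3%. In Friday's the incoming ligand, the limiting reagent, stood at 0% of its charge, with 28.1 mM of decomposed reagent.

    starting complex + incoming ligand → leaving ligand + complex with one exchanged (k = 48.6 /M/h)
    complex with one exchanged + incoming ligand → leaving ligand + complex with two exchanged (k = 125 /M/h)
    complex with two exchanged + incoming ligand ⇌ leaving ligand + complex with three exchanged (K = 0.954, k = 6.14 /M/h)
    incoming ligand → decomposed reagent (k = 0.808 /h)

A neighbour of Friday's flask was charged with 48 mM of starting complex. Its equivalents fell from 3.00 to 1.19 equiv, which put it beside theta at 1.21, so the same reckoning read 21.4% for the complex with one exchanged. The neighbour flask gave 20.4%. Its largest holder was starting complex at 44.5%, with the complex with two exchanged at 35.2%, against 23.4% in Monday's at 1.20 equivalents.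

The numbers in the tables were computed with constants of no real substance; scatter was added.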